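**Retrosynthetic overview**
- The target is the tris-TBS ether of the (2S)-flavanone with the silyl groups removed; rings A and B are bought as aromatic starting materials, and only ring C (the pyranone) is built.
- The strategy rests on C2 of ring C: it is a benzylic carbon on O1, next to the C3 methylene that is alpha to the C4 ketone. C2–C3 is therefore cut to a carbene at C3 (an aryl diazomethyl ketone) and a C–H bond of an ortho ArO–CH2–Ar' ether.
- The diazomethyl ketone comes from the corresponding methyl ketone by detrifluoroacetylative diazo transfer.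
- The O1–CH2 bond comes from a Mitsunobu coupling of 2,4-bis-O-TBS phloroacetophenone with 3-TBSO-4-prenyloxybenzyl alcohol.
- The benzyl alcohol comes from 3,4-dihydroxybenzaldehyde by 4-O-prenylation, silylation and reduction.

Key step: step 7

Assumption: the sense of induction of the prolinate catalyst on this diazoketone cannot be predicted with certainty; the ligand enantiomer with which the insertion favours the (2S)-product is the one used.

**Step 1**
Reactants: 1 2,4,6-trihydroxyacetophenone (dried)
Product: 2 1-[2,4-bis(tert-butyldimethylsilyloxy)-6-hydroxyphenyl]ethanone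
Conditions: TBSCl (2.1 equiv), imidazole, CH2Cl2/DMF, 0 °C → rt
Reagents that add atoms: tert-butyldimethylsilyl chloride, CC(C)(C)[Si](C)(C)Cl
Why: Phenol silylation takes the 4-OH and one ortho OH, while the remaining ortho OH is held in a hydrogen bond to the acetyl carbonyl and should stay free with two equivalents of silyl chloride.

**Step 2**
Reactants: 3 3,4-dihydroxybenzaldehyde; 4 prenyl bromide
Product: 5 3-hydroxy-4-(3-methylbut-2-enyloxy)benzaldehyde
Conditions: NaHCO3, DMF, 40 °C
Reagents that add atoms: none
Why: Williamson etherification under weak base, in which only the more acidic 4-OH (para to the formyl group) is deprotonated and alkylated by SN2 at the primary allylic bromide.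

**Step 3**
Reactants: 5 3-hydroxy-4-(3-methylbut-2-enyloxy)benzaldehyde
Product: 6 3-(tert-butyldimethylsilyloxy)-4-(3-methylbut-2-enyloxy)benzaldehyde
Conditions: TBSCl, imidazole, CH2Cl2, rt
Reagents that add atoms: tert-butyldimethylsilyl chloride, CC(C)(C)[Si](C)(C)Cl
Why: Standard silylation of the remaining phenol, to which the aldehyde and the prenyl ether are inert.

**Step 4**
Reactants: 6 3-(tert-butyldimethylsilyloxy)-4-(3-methylbut-2-enyloxy)benzaldehyde
Product: 7 [3-(tert-butyldimethylsilyloxy)-4-(3-methylbut-2-enyloxy)phenyl]methanol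
Conditions: NaBH4, THF/MeOH, 0 °C
Reagents that add atoms: none
Why: Borohydride reduction of the aromatic aldehyde, which at 0 °C should leave the aryl silyl ether and the trisubstituted alkene untouched.

**Step 5**
Reactants: 2 1-[2,4-bis(tert-butyldimethylsilyloxy)-6-hydroxyphenyl]ethanone; 7 [3-(tert-butyldimethylsilyloxy)-4-(3-methylbut-2-enyloxy)phenyl]methanol
Product: 8 1-[2,4-bis(tert-butyldimethylsilyloxy)-6-{[3-(tert-butyldimethylsilyloxy)-4-(3-methylbut-2-enyloxy)phenyl]methoxy}phenyl]ethanone
Conditions: PPh3, DIAD, THF, 0 °C → rt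
Reagents that add atoms: none
Why: Mitsunobu etherification, in which the primary benzylic alcohol is activated as its alkoxyphosphonium salt and displaced by the chelated phenol under neutral conditions that keep the three aryl silyl ethers.

**Step 6**
Reactants: 8 1-[2,4-bis(tert-butyldimethylsilyloxy)-6-{[3-(tert-butyldimethylsilyloxy)-4-(3-methylbut-2-enyloxy)phenyl]methoxy}phenyl]ethanone
Product: 10 2-diazo-1-[2,4-bis(tert-butyldimethylsilyloxy)-6-{[3-(tert-butyldimethylsilyloxy)-4-(3-methylbut-2-enyloxy)phenyl]methoxy}phenyl]ethanone, via trifluoroacetyl diketone 9 (not isolated)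
Conditions: LiHMDS (1.1 equiv), THF, −78 °C; CF3CO2CH2CF3, −78 °C; cold dil. HCl quench, crude 9 used directly; MsN3, Et3N, H2O (1 equiv), MeCN, rt
Reagents that add atoms: methanesulfonyl azide, CS(=O)(=O)N=[N+]=[N-] (the two diazo nitrogens of 10); 2,2,2-trifluoroethyl trifluoroacetate, O=C(OCC(F)(F)F)C(F)(F)F (the CF3CO group of 9 only)
Why: Detrifluoroacetylative diazo transfer (Danheiser), in which the kinetic lithium enolate of the methyl ketone is C-acylated, the activated diketone takes the diazo group from the sulfonyl azide and loses the trifluoroacetyl group as the N-acylsulfonamide, the low temperature being meant to keep the ortho silyl ether in place.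

**Step 7**
Reactants: 10 2-diazo-1-[2,4-bis(tert-butyldimethylsilyloxy)-6-{[3-(tert-butyldimethylsilyloxy)-4-(3-methylbut-2-enyloxy)phenyl]methoxy}phenyl]ethanone
Product: 11 (2S)-5,7-bis(tert-butyldimethylsilyloxy)-2-[3-(tert-butyldimethylsilyloxy)-4-(3-methylbut-2-enyloxy)phenyl]chroman-4-one
Conditions: Rh2(BSP)4 [dirhodium tetrakis(N-benzenesulfonylprolinate)] (2 mol%, the enantiomer that gives 2S), CH2Cl2, slow addition of 10 by syringe pump (final ca. 0.005 M), 0 °C → rt
Reagents that add atoms: none
Why: Loss of dinitrogen from 10 on the chiral dirhodium prolinate gives an electrophilic rhodium carbene at the future C3, which engages one of the two enantiotopic C–H bonds of the ortho ArO–CH2–Ar' group in a concerted, asynchronous three-centre (hydride-transfer-like) transition state and forms C2–C3 as the catalyst is released. The closest known reaction type is the Rh(II)-catalysed intramolecular C–H insertion of ortho-alkoxyaryl diazoketones alpha to the ether oxygen, which gives chroman-4-ones. The pyranone closes as a six-membered ring by 1,6-insertion (carbene carbon, C4, C4a, C8a, O1, C2), since the 1,5-position is the ether oxygen and carries no hydrogen. C2 is the only new stereocentre, and its (S) configuration is set by the catalyst, whose chiral carboxylate ligands distinguish the two enantiotopic benzylic hydrogens. The step needs insertion to outrun oxonium-ylide formation at O1 with [1,2]-benzyl shift, attack on the prenyl alkene and carbene dimerisation: the CH2 is activated by O1 and by the para-alkoxy ring, O1 is a weakly nucleophilic aryl ether oxygen conjugated to the acyl group, the other ortho oxygen carries a bulky silyl group with no activated C–H within reach, the alkene could be reached only through a macrocycle, and slow addition at high dilution suppresses bimolecular paths.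

**Step 8**
Reactants: 11 (2S)-5,7-bis(tert-butyldimethylsilyloxy)-2-[3-(tert-butyldimethylsilyloxy)-4-(3-methylbut-2-enyloxy)phenyl]chroman-4-one
Product: 12 monotesone A, (2S)-5,7-dihydroxy-2-[3-hydroxy-4-(3-methylbut-2-enyloxy)phenyl]chroman-4-one
Conditions: HF·pyridine, excess pyridine, THF, 0 °C → rt
Reagents that add atoms: none
Why: Fluoride-mediated Si–O cleavage under pyridine-buffered, non-basic conditions, so that no phenoxide or enolate forms that could open the pyranone by retro-oxa-Michael reaction and racemise C2, while the prenyl ether should tolerate buffered HF.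

**Compound list**
1 | 2,4,6-trihydroxyacetophenone | CC(=O)c1c(O)cc(O)cc1O | starting material
2 | 1-[2,4-bis(tert-butyldimethylsilyloxy)-6-hydroxyphenyl]ethanone | CC(=O)c1c(O)cc(O[Si](C)(C)C(C)(C)C)cc1O[Si](C)(C)C(C)(C)C | intermediate
3 | 3,4-dihydroxybenzaldehyde | O=Cc1ccc(O)c(O)c1 | starting material
4 | prenyl bromide (1-bromo-3-methylbut-2-ene) | CC(C)=CCBr | starting material
5 | 3-hydroxy-4-(3-methylbut-2-enyloxy)benzaldehyde | CC(C)=CCOc1ccc(C=O)cc1O | intermediate
6 | 3-(tert-butyldimethylsilyloxy)-4-(3-methylbut-2-enyloxy)benzaldehyde | CC(C)=CCOc1ccc(C=O)cc1O[Si](C)(C)C(C)(C)C | intermediate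
7 | [3-(tert-butyldimethylsilyloxy)-4-(3-methylbut-2-enyloxy)phenyl]methanol | CC(C)=CCOc1ccc(CO)cc1O[Si](C)(C)C(C)(C)C | intermediate
8 | 1-[2,4-bis(tert-butyldimethylsilyloxy)-6-{[3-(tert-butyldimethylsilyloxy)-4-(3-methylbut-2-enyloxy)phenyl]methoxy}phenyl]ethanone | CC(C)=CCOc1ccc(COc2cc(O[Si](C)(C)C(C)(C)C)cc(O[Si](C)(C)C(C)(C)C)c2C(C)=O)cc1O[Si](C)(C)C(C)(C)C | intermediate
9 | 4,4,4-trifluoro-1-[2,4-bis(tert-butyldimethylsilyloxy)-6-{[3-(tert-butyldimethylsilyloxy)-4-(3-methylbut-2-enyloxy)phenyl]methoxy}phenyl]butane-1,3-dione (not isolated) | CC(C)=CCOc1ccc(COc2cc(O[Si](C)(C)C(C)(C)C)cc(O[Si](C)(C)C(C)(C)C)c2C(=O)CC(=O)C(F)(F)F)cc1O[Si](C)(C)C(C)(C)C | intermediate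
10 | 2-diazo-1-[2,4-bis(tert-butyldimethylsilyloxy)-6-{[3-(tert-butyldimethylsilyloxy)-4-(3-methylbut-2-enyloxy)phenyl]methoxy}phenyl]ethanone | CC(C)=CCOc1ccc(COc2cc(O[Si](C)(C)C(C)(C)C)cc(O[Si](C)(C)C(C)(C)C)c2C(=O)C=[N+]=[N-])cc1O[Si](C)(C)C(C)(C)C | intermediate
11 | (2S)-5,7-bis(tert-butyldimethylsilyloxy)-2-[3-(tert-butyldimethylsilyloxy)-4-(3-methylbut-2-enyloxy)phenyl]chroman-4-one | CC(C)=CCOc1ccc([C@@H]2CC(=O)c3c(O[Si](C)(C)C(C)(C)C)cc(O[Si](C)(C)C(C)(C)C)cc3O2)cc1O[Si](C)(C)C(C)(C)C | intermediate
12 | monotesone A, (2S)-5,7-dihydroxy-2-[3-hydroxy-4-(3-methylbut-2-enyloxy)phenyl]chroman-4-one | CC(C)=CCOc1ccc([C@@H]2CC(=O)c3c(O)cc(O)cc3O2)cc1O | target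

**Totals**
Total step count: 8.
Longest linear sequence: 7 steps (steps 2, 3, 4, 5, 6, 7, 8 from 3,4-dihydroxybenzaldehyde).

**Steps most likely to fail**

Step 7. The carbene may be diverted before it inserts: attack of O1 on the carbene gives an oxonium ylide that can undergo [1,2]-benzyl shift with ring contraction, the carbene may add to the B ring, or the catalyst may discriminate poorly between the two enantiotopic hydrogens. The fallback builds ring C without a carbene and sets C2 by kinetic resolution. It sets out from acetophenone 2 and aldehyde 6. A pyrrolidine-mediated aldol condensation with oxa-Michael closure (Kabbe-type; pyrrolidine, MeCN, 50 °C) should give racemic 5,7,3'-tris-O-TBS flavanone F1. Noyori asymmetric transfer hydrogenation (RuCl(p-cymene)(TsDPEN), HCO2H/Et3N, EtOAc, rt, stopped near half conversion, with the ligand enantiomer chosen so that the (2R)-ketone is reduced faster) should then turn the unwanted enantiomer into the cis-(2R,4R)-flavan-4-ol F2. The unreacted (2S)-flavanone is compound 11, where the route is rejoined.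

Step 6. The ortho aryl silyl group may migrate from oxygen to the neighbouring lithium enolate oxygen (1,5 O→O shift), or aryl silyl ethers may be hydrolysed in the aqueous amine stage of the diazo transfer. The fallback avoids enolate chemistry and makes the diazoketone by acylating diazomethane. It sets out from benzyl alcohol 7 and commercial 2,4,6-trihydroxybenzaldehyde F3. Bis-silylation (TBSCl, imidazole, CH2Cl2/DMF) should give 2,4-bis(tert-butyldimethylsilyloxy)-6-hydroxybenzaldehyde F4. Mitsunobu coupling with 7 (PPh3, DIAD, THF) should give the benzyl ether aldehyde F5. Pinnick oxidation (NaClO2, NaH2PO4, large excess of 2-methyl-2-butene, t-BuOH/H2O) should give the benzoic acid F6. Ghosez reagent (1-chloro-N,N,2-trimethylpropenylamine, CH2Cl2, 0 °C) should give the acid chloride F7, and excess diazomethane (Et2O, 0 °C) should give diazoketone 10, where the route is rejoined.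

Step 5. The chelated, flanked phenol may couple sluggishly, and the electron-rich benzylic alkoxyphosphonium salt may ionise and alkylate the electron-rich ring at carbon or oligomerise. The fallback replaces the redox condensation by a silver-assisted alkylation. It sets out from benzyl alcohol 7. Appel bromination (CBr4, PPh3, CH2Cl2, 0 °C) should give the benzylic bromide F8, which is used at once. O-Alkylation of phenol 2 with F8 (Ag2O, CH2Cl2, dark, rt), under neutral conditions that spare the aryl silyl ethers, should give ether 8, where the route is rejoined.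

**Further compounds**
F1 | step 7 | racemic 5,7-bis(tert-butyldimethylsilyloxy)-2-[3-(tert-butyldimethylsilyloxy)-4-(3-methylbut-2-enyloxy)phenyl]chroman-4-one | CC(C)=CCOc1ccc(C2CC(=O)c3c(O[Si](C)(C)C(C)(C)C)cc(O[Si](C)(C)C(C)(C)C)cc3O2)cc1O[Si](C)(C)C(C)(C)C
F2 | step 7 | (2R,4R)-5,7-bis(tert-butyldimethylsilyloxy)-2-[3-(tert-butyldimethylsilyloxy)-4-(3-methylbut-2-enyloxy)phenyl]chroman-4-ol | CC(C)=CCOc1ccc([C@H]2C[C@@H](O)c3c(O[Si](C)(C)C(C)(C)C)cc(O[Si](C)(C)C(C)(C)C)cc3O2)cc1O[Si](C)(C)C(C)(C)C
F3 | step 6 | 2,4,6-trihydroxybenzaldehyde | O=Cc1c(O)cc(O)cc1O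
F4 | step 6 | 2,4-bis(tert-butyldimethylsilyloxy)-6-hydroxybenzaldehyde | O=Cc1c(O)cc(O[Si](C)(C)C(C)(C)C)cc1O[Si](C)(C)C(C)(C)C
F5 | step 6 | 2,4-bis(tert-butyldimethylsilyloxy)-6-{[3-(tert-butyldimethylsilyloxy)-4-(3-methylbut-2-enyloxy)phenyl]methoxy}benzaldehyde | CC(C)=CCOc1ccc(COc2cc(O[Si](C)(C)C(C)(C)C)cc(O[Si](C)(C)C(C)(C)C)c2C=O)cc1O[Si](C)(C)C(C)(C)C
F6 | step 6 | 2,4-bis(tert-butyldimethylsilyloxy)-6-{[3-(tert-butyldimethylsilyloxy)-4-(3-methylbut-2-enyloxy)phenyl]methoxy}benzoic acid | CC(C)=CCOc1ccc(COc2cc(O[Si](C)(C)C(C)(C)C)cc(O[Si](C)(C)C(C)(C)C)c2C(=O)O)cc1O[Si](C)(C)C(C)(C)C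
F7 | step 6 | 2,4-bis(tert-butyldimethylsilyloxy)-6-{[3-(tert-butyldimethylsilyloxy)-4-(3-methylbut-2-enyloxy)phenyl]methoxy}benzoyl chloride | CC(C)=CCOc1ccc(COc2cc(O[Si](C)(C)C(C)(C)C)cc(O[Si](C)(C)C(C)(C)C)c2C(=O)Cl)cc1O[Si](C)(C)C(C)(C)C
F8 | step 5 | 4-(bromomethyl)-2-(tert-butyldimethylsilyloxy)-1-(3-methylbut-2-enyloxy)benzene | CC(C)=CCOc1ccc(CBr)cc1O[Si](C)(C)C(C)(C)C
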